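## Analysis of the target

- The target has a 1,4-dimethylcyclohex-3-ene core, numbered here C1 (quaternary), C2 and C3 (methylene), C4 (methyl-bearing alkene carbon), C5 (alkene CH) and C6 (benzylic CH). It carries two 5,7-dimethoxycoumarin units, both attached through their C8: coumarin A through an (E)-ethenyl link to C1, coumarin B directly to C6.
- There are only two stereocentres and they are adjacent: C1 (R, quaternary) and C6 (R). The ethenyl arm on C1 and the aryl group on C6 are cis, so the C1 methyl group is trans to the aryl group.
- Sensitive groups are the two lactones (hydride, hydroxide), the styrene-type E alkene (light) and the C4=C5 alkene. The C6–H next to that alkene is both allylic and benzylic, so acid- or base-induced migration into conjugation would erase C6, and a free ortho phenol can add across the alkene under strong acid.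
- The alkene of the arm, the C1–C6 bond and C4=C5 form a 1,5-diene, so prolonged strong heating late in the route is best avoided.
- The difficulty lies in the vicinal quaternary/benzylic pair with a di-ortho-oxygenated aryl group on C6, in two one-carbon groups on C1 at different oxidation levels (CH3 and CH=), and in the hindered C8 positions of both coumarins.
- The strategy rests on one feature. The ring oxygen of coumarin B sits ortho to the C6–aryl bond, and C1 carries a carbon substituent cis to that aryl group. The path O–aryl–C6–C1–C is therefore the O1–C8a–C4a–C4–C3–C2 path of a second, temporary coumarin, in which C6 and C1 are C4 and C3 of a 5,7-dimethoxycoumarin-3-carboxylate.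
- The C3=C4 bond of that coumarin ester is a cis-locked, doubly activated dienophile. A Diels–Alder reaction across it forms C1–C2 and C5–C6, and a silyl group on the diene allows the new alkene to be moved to C4=C5. The lactone carbonyl later becomes the ethenyl carbon, the ester becomes the C1 methyl, and the phenol oxygen becomes O1 of coumarin B.

## Retrosynthetic reasoning

**C8 (coumarin A)–ethenyl bond.** Target 25 is cut into alkenyl iodide 21 and aryl boronate 24 (Suzuki coupling). This is the only bond joining two large halves, it touches neither stereocentre, and the E geometry is already fixed in 21. The forward reaction has to couple a hindered, di-ortho-oxygenated boronate under a base mild enough for two lactones. Boronate 24 goes back through iodide 23 to the parent coumarin 22.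

**Pyranone of coumarin B.** In 21 the C3=C4 bond and the O1–C2 bond are cut (Wittig lactonisation through acyl ylide 20), then the C4–C4a bond (formyl group of 19), leading to phenol 18. The phenol oxygen of 18 is the future O1 and its only free ortho carbon is the future C4a, so a phenol-directed formylation cannot go astray. This ring is built before the coupling so that neither coumarin A nor the styrene/1,5-diene unit sees these conditions.

**Iodoalkene.** The C=C bond of 18 is cut to the aldehyde that is stored as lactol 17 (Takai olefination). The aldehyde carbon sits on the quaternary C1, so it cannot enolise and the stereocentre is safe.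

**Oxidation levels at C1.** Lactol 17 comes from acetal 16, which comes through mesylate 15 and alcohol 14 from ester acetal 13, lactol 12 and finally lactone ester 11. The two carbonyl groups of 11 differ in kind, an aryl lactone and a methyl ester. The more electrophilic lactone is therefore reduced first and parked as a cyclic acetal, which protects the aldehyde level and the phenol together. The ester is then taken down to the methyl group.

**Key disconnection.** Lactone ester 11 is cut at C6a–C7 and C10–C10a (C1–C2 and C5–C6 of the core) into coumarin ester 4 and silyl diene 9, by way of silyl adduct 10. One step then makes the carbocycle and both stereocentres. The hindered C6–aryl bond never has to be formed, because it is already present as C4–C4a of 4. A plain 2-methylbutadiene would leave the alkene at C3=C4. Silicon on the diene terminus that bonds to coumarin C4 gives an allylsilane instead, and protodesilylation delivers the alkene to C4=C5. The forward reaction must overcome the low reactivity of the dimethoxy-substituted dienophile and select one face.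

**Dienophile.** Coumarin ester 4 is cut at C3=C4 and at the lactone C–O bond into salicylaldehyde 1 and malonate 2 (Knoevenagel condensation through 3).

**Diene.** Diene 9 is cut at the terminal C=C (Wittig reaction of aldehyde 8), which comes from allylic alcohol 7 and, by cutting the C2–methyl bond, from silyl propargylic alcohol 5. The geometry matters: silicon must be trans to the vinyl group so that it lies outside the s-cis diene. A shorter route by hydrohalogenation of a silylalkyne and vinyl coupling was not used, because anti addition would place silicon cis to the vinyl group. The chelate 6 of the carbomagnesiation fixes the required geometry.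

## Alternatives that were turned down

**Alternative 1: benzannulation that builds the arene of coumarin B on C6.** The benzene ring of coumarin B is disconnected completely. A cyclohexenyl silyl ynol ether A2 and 3-methoxycyclobutenone A3 would be heated together: the vinylketene from A3 adds to the alkyne, and ring opening and 6π electrocyclisation give the resorcinol monosilyl ether A1.

- For: the hindered C6–aryl bond is not made by substitution. The two ortho oxygens come out differentiated (free phenol and silyl ether) in a pattern fixed by the mechanism. A1 already carries the C1 methyl and a vinyl group at the right oxidation level, so on that point it is stronger than the chosen route, which spends steps 7–11 on adjusting C1.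
- Against: the key step creates neither stereocentre nor the carbocycle. The cis C1/C6 cyclohexene must first be made enantioselectively and then carried to the hydrolytically labile ynol ether A2, through a homologation next to an epimerisable C6. A2 contains a 1,5-enyne and a 1,5-diene that must survive the heating. The [2+2] step has to take place beside a quaternary carbon.
- Comparison: the route would be longer overall. The chosen strategy offers ring, both stereocentres and the aryl attachment in one step from two achiral pieces.

**Alternative 2: ring-rearrangement metathesis of a cyclobutene.** The C4=C5 bond and the vinyl C=C are disconnected. A ruthenium alkylidene would open cyclobutene A5 (aryl and methyl cis on the four-membered ring, with a 3-methylbut-3-enyl chain on the quaternary carbon) and the carbene at the future C5 would close onto the isopropenyl group to give A4.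

- For: strain release drives the step, the conditions are neutral, the stereocentres are not touched, and A4 has the methyl, the vinyl and a protected phenol in place.
- Against: the stereochemical problem is only moved into A5, a cyclobutene with a quaternary centre next to a di-ortho-substituted aryl group, for which no direct asymmetric construction is evident. If the metal ends on the other cyclobutene carbon, closure onto the isopropenyl group gives a cyclopentene instead. Ring-opening oligomerisation competes with the slow closure to a trisubstituted alkene.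
- Comparison: it is at best equal after the key step and clearly worse before it.

**Alternative 3: aryl ester tether that delivers the arene to C6.** The C6–aryl bond is disconnected intramolecularly. In the 3,5-dimethoxyphenyl ester A7 a Lewis acid would ionise the tertiary allylic alcohol at C4, and the ortho carbon of the ester aryl group would attack the allyl cation at C6 to give the cis-fused lactone A6.

- For: the six-membered tether enforces the cis relationship. The C1 methyl is present from the start. A6 is one hydride reduction away from lactol 17, so steps 7–11 of the chosen route would be saved. On step economy after the key step this alternative is stronger.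
- Against: the configuration at C1 is not created here; an enantioenriched α-methyl quaternary cyclohexenecarboxylic acid is needed beforehand, with several steps to install the tertiary alcohol. The tertiary allyl cation readily loses a proton to give dienes. The aryl ester is a weakened nucleophile that must reach C6 from the unfavourable s-cis ester conformation, at a secondary terminus next to a quaternary carbon, and Lewis acids can also trigger Fries migration or ester cleavage.
- Comparison: the chosen strategy sets both centres and the ring together under catalyst control from achiral materials. It pays for this with extra functional-group steps and with the uncertain reactivity of its dienophile.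

Key step: step 5

Assumption: the sense of asymmetric induction of the copper complex on this dienophile cannot be derived with certainty; the (S,S)-tert-butyl bis(oxazoline) ligand, 2,2'-(propane-2,2-diyl)bis[(4S)-4-tert-butyl-4,5-dihydro-1,3-oxazole], is written, and its (R,R) antipode would be used if the first adduct proved to be the enantiomer of 11.

## Route

Step 1
Reactants: 1 2-hydroxy-4,6-dimethoxybenzaldehyde; 2 dimethyl malonate
Product: 4 methyl 5,7-dimethoxy-2-oxo-2H-chromene-3-carboxylate, via benzylidenemalonate 3 (not isolated)
Conditions: piperidine (cat.), AcOH (cat.), MeOH, reflux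
Reagents that add atoms: none
Why: Knoevenagel condensation gives 3, whose ortho phenol closes onto the cis ester by intramolecular transesterification; this is the standard entry to coumarin-3-carboxylates.

Step 2
Reactants: 5 3-(trimethylsilyl)prop-2-yn-1-ol
Product: 7 (E)-2-methyl-3-(trimethylsilyl)prop-2-en-1-ol, via alkenylmagnesium chelate 6 (not isolated)
Conditions: MeMgBr (3 equiv), CuI (10 mol%), Et2O, 0 °C → reflux; aq. NH4Cl
Reagents that add atoms: methylmagnesium bromide, C[Mg]Br
Why: Copper-catalysed anti-carbomagnesiation of a propargylic alcohol (Duboudin type): the alkoxide directs methyl to C2 and magnesium to the silyl-bearing C3, held in five-membered chelate 6. Protonolysis with retention leaves silicon cis to methyl and trans to the CH2OH group.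

Step 3
Reactants: 7 (E)-2-methyl-3-(trimethylsilyl)prop-2-en-1-ol
Product: 8 (E)-2-methyl-3-(trimethylsilyl)prop-2-enal
Conditions: MnO2, pentane, rt
Reagents that add atoms: none
Why: Allylic alcohol oxidation with MnO2 under neutral conditions, which should not isomerise or desilylate the vinylsilane; the volatile aldehyde is carried on as a filtered solution.

Step 4
Reactants: 8 (E)-2-methyl-3-(trimethylsilyl)prop-2-enal
Product: 9 (E)-trimethyl(2-methylbuta-1,3-dien-1-yl)silane
Conditions: Ph3PCH3Br, KOt-Bu, Et2O, 0 °C → rt
Reagents that add atoms: methyltriphenylphosphonium bromide, C[P+](c1ccccc1)(c1ccccc1)c1ccccc1.[Br-]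
Why: Wittig methylenation of an enal; the trisubstituted vinylsilane geometry is not involved, so silicon stays trans to the new vinyl group. The volatile diene is purified by distillation.

Step 5
Reactants: 4 methyl 5,7-dimethoxy-2-oxo-2H-chromene-3-carboxylate; 9 (E)-trimethyl(2-methylbuta-1,3-dien-1-yl)silane
Product: 11 methyl (6aS,10aS)-1,3-dimethoxy-9-methyl-6-oxo-7,8-dihydro-6H-benzo[c]chromene-6a(10aH)-carboxylate, via silyl adduct 10 (not isolated)
Conditions: Cu(OTf)2 (20 mol%), (S,S)-t-Bu-box (22 mol%), 4 Å MS, CH2Cl2, 10 kbar, 25 °C; then CF3CO2H, CH2Cl2, 0 °C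
Reagents that add atoms: none
Why: Proposed new method: the lactone and ester carbonyls of 4 chelate the divalent copper centre, which lowers the LUMO of the C3=C4 bond, and diene 9 adds in an asynchronous [4+2] cycloaddition in which its silyl-bearing terminus bonds first to coumarin C4 while positive charge builds on the methyl-bearing carbon (tertiary and β to silicon), after which the CH2 terminus closes onto C3. The closest known reactions are the thermal, high-pressure and Lewis-acid Diels–Alder additions of 3-alkoxycarbonylcoumarins to alkyl-substituted butadienes and the copper bis(oxazoline)-catalysed cycloadditions and conjugate additions of two-point-binding alkylidene malonates; the enantioselective version on a coumarin ester with a silyl diene is the untested part. The cyclohexene closes in this single intermolecular (4π+2π) event, suprafacial on both partners, so C6a and C10a must come out cis-fused because the dienophile double bond is locked cis in the lactone ring. The absolute configuration of both centres is set together by the face of the chelated coumarin that the tert-butyl groups of the ligand leave open. The step needs the silyl terminus on coumarin C4, which is secured because the methyl group and the β-silicon effect stabilise charge on the same carbon. Endo/exo selectivity is irrelevant, since the silyl-bearing C10 of 10 is flattened when CF3CO2H protonates the allylsilane at C8 and silicon leaves, which moves the alkene to C9=C10. The two methoxy groups make 4 a poor dienophile, hence the pressure.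

Step 6
Reactants: 11 methyl (6aS,10aS)-1,3-dimethoxy-9-methyl-6-oxo-7,8-dihydro-6H-benzo[c]chromene-6a(10aH)-carboxylate
Product: 12 methyl (6aR,10aS)-6-hydroxy-1,3-dimethoxy-9-methyl-7,8-dihydro-6H-benzo[c]chromene-6a(10aH)-carboxylate (C6 epimers)
Conditions: i-Bu2AlH (1.1 equiv), toluene, −78 °C; aq. potassium sodium tartrate
Reagents that add atoms: none
Why: Partial reduction of a lactone to a lactol: the aryl ester carbonyl is more electrophilic than the methyl ester on the same carbon, and its tetrahedral aluminate is stable at −78 °C. The change of the C6a descriptor is a priority change only; no stereocentre is touched.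

Step 7
Reactants: 12 methyl (6aR,10aS)-6-hydroxy-1,3-dimethoxy-9-methyl-7,8-dihydro-6H-benzo[c]chromene-6a(10aH)-carboxylate (C6 epimers)
Product: 13 methyl (6aR,10aS)-1,3,6-trimethoxy-9-methyl-7,8-dihydro-6H-benzo[c]chromene-6a(10aH)-carboxylate (C6 epimers)
Conditions: MeOH, PPTS (cat.), 3 Å MS, 40 °C
Reagents that add atoms: methanol, CO
Why: Acid-catalysed acetalisation of a lactol through the cyclic oxocarbenium ion. Mild acid rather than base is chosen because the open form is an α-formyl ester that alkoxide would deformylate by a retro-Claisen reaction.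

Step 8
Reactants: 13 methyl (6aR,10aS)-1,3,6-trimethoxy-9-methyl-7,8-dihydro-6H-benzo[c]chromene-6a(10aH)-carboxylate (C6 epimers)
Product: 14 [(6aS,10aS)-1,3,6-trimethoxy-9-methyl-7,8-dihydro-6H-benzo[c]chromen-6a(10aH)-yl]methanol (C6 epimers)
Conditions: LiAlH4, THF, 0 °C
Reagents that add atoms: none
Why: Ester reduction with LiAlH4; the cyclic acetal, the aryl ethers and the alkene are inert to hydride.

Step 9
Reactants: 14 [(6aS,10aS)-1,3,6-trimethoxy-9-methyl-7,8-dihydro-6H-benzo[c]chromen-6a(10aH)-yl]methanol (C6 epimers)
Product: 15 [(6aS,10aS)-1,3,6-trimethoxy-9-methyl-7,8-dihydro-6H-benzo[c]chromen-6a(10aH)-yl]methyl methanesulfonate (C6 epimers)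
Conditions: MsCl, Et3N, CH2Cl2, 0 °C
Reagents that add atoms: methanesulfonyl chloride, CS(=O)(=O)Cl
Why: Sulfonylation of a primary alcohol through the sulfene; the basic medium keeps the acetal intact.

Step 10
Reactants: 15 [(6aS,10aS)-1,3,6-trimethoxy-9-methyl-7,8-dihydro-6H-benzo[c]chromen-6a(10aH)-yl]methyl methanesulfonate (C6 epimers)
Product: 16 (6aS,10aS)-1,3,6-trimethoxy-6a,9-dimethyl-6a,7,8,10a-tetrahydro-6H-benzo[c]chromene (C6 epimers)
Conditions: LiEt3BH, THF, reflux
Reagents that add atoms: none
Why: Hydride displacement of a primary sulfonate by LiEt3BH, the reagent of choice for hindered and neopentyl-type sulfonates. The neopentyl position has no β-hydrogen, so elimination cannot compete.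

Step 11
Reactants: 16 (6aS,10aS)-1,3,6-trimethoxy-6a,9-dimethyl-6a,7,8,10a-tetrahydro-6H-benzo[c]chromene (C6 epimers)
Product: 17 (6aS,10aS)-1,3-dimethoxy-6a,9-dimethyl-6a,7,8,10a-tetrahydro-6H-benzo[c]chromen-6-ol (C6 epimers)
Conditions: 1 M HCl, THF, rt
Reagents that add atoms: water, O
Why: Hydrolysis of a mixed aryl alkyl acetal. Dilute aqueous acid at room temperature is mild enough that the phenol does not add across the C9=C10 alkene and the alkene does not migrate.

Step 12
Reactants: 17 (6aS,10aS)-1,3-dimethoxy-6a,9-dimethyl-6a,7,8,10a-tetrahydro-6H-benzo[c]chromen-6-ol (C6 epimers)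
Product: 18 2-[(1R,6S)-6-[(E)-2-iodoethenyl]-3,6-dimethylcyclohex-2-en-1-yl]-3,5-dimethoxyphenol
Conditions: CrCl2 (8 equiv), CHI3 (3 equiv), THF/dioxane, 0 °C → rt
Reagents that add atoms: iodoform, IC(I)I
Why: Takai olefination: the geminal dichromium reagent adds to the hydroxy aldehyde tautomer of the lactol and anti elimination gives the E iodoalkene, favoured further by the quaternary α-carbon. The aldehyde cannot enolise, so C6 of the cyclohexene is not at risk.

Step 13
Reactants: 18 2-[(1R,6S)-6-[(E)-2-iodoethenyl]-3,6-dimethylcyclohex-2-en-1-yl]-3,5-dimethoxyphenol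
Product: 19 2-hydroxy-3-[(1R,6S)-6-[(E)-2-iodoethenyl]-3,6-dimethylcyclohex-2-en-1-yl]-4,6-dimethoxybenzaldehyde
Conditions: MgCl2, Et3N, (CH2O)n, THF, reflux
Reagents that add atoms: paraformaldehyde (reacts as formaldehyde), C=O
Why: Casnati–Skattebøl ortho-formylation: the magnesium phenoxide delivers formaldehyde only to the one free ortho carbon, and hydride transfer to a second formaldehyde gives the salicylaldehyde. The position between the two methoxy groups is para to the oxygen and is not reached.

Step 14
Reactants: 19 2-hydroxy-3-[(1R,6S)-6-[(E)-2-iodoethenyl]-3,6-dimethylcyclohex-2-en-1-yl]-4,6-dimethoxybenzaldehyde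
Product: 21 8-[(1R,6S)-6-[(E)-2-iodoethenyl]-3,6-dimethylcyclohex-2-en-1-yl]-5,7-dimethoxy-2H-chromen-2-one, via acyl ylide 20 (not isolated)
Conditions: Ph3P=C=C=O, toluene, reflux
Reagents that add atoms: (triphenylphosphoranylidene)ketene, O=C=C=P(c1ccccc1)(c1ccccc1)c1ccccc1
Why: Bestmann ylide annulation: the phenol adds to the ketene to give aryl ester ylide 20, and an intramolecular Wittig reaction with the ortho aldehyde forms the cis alkene inside the lactone. The coumarin thus forms at 110 °C without a separate E to Z isomerisation.

Step 15
Reactants: 22 5,7-dimethoxy-2H-chromen-2-one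
Product: 23 8-iodo-5,7-dimethoxy-2H-chromen-2-one
Conditions: NIS, CF3CO2H (cat.), MeCN, rt
Reagents that add atoms: N-iodosuccinimide, O=C1CCC(=O)N1I
Why: Electrophilic aromatic iodination: C8 is ortho to the C7 methoxy group and the ring oxygen and para to the C5 methoxy group, and it is less shielded than C6, which lies between two methoxy groups.

Step 16
Reactants: 23 8-iodo-5,7-dimethoxy-2H-chromen-2-one
Product: 24 5,7-dimethoxy-8-(4,4,5,5-tetramethyl-1,3,2-dioxaborolan-2-yl)-2H-chromen-2-one
Conditions: B2pin2, PdCl2(dppf) (5 mol%), KOAc, dioxane, 90 °C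
Reagents that add atoms: bis(pinacolato)diboron, CC1(C)OB(OC1(C)C)B1OC(C)(C)C(C)(C)O1
Why: Miyaura borylation of an aryl iodide; the weak acetate base leaves the lactone closed.

Step 17
Reactants: 21 8-[(1R,6S)-6-[(E)-2-iodoethenyl]-3,6-dimethylcyclohex-2-en-1-yl]-5,7-dimethoxy-2H-chromen-2-one; 24 5,7-dimethoxy-8-(4,4,5,5-tetramethyl-1,3,2-dioxaborolan-2-yl)-2H-chromen-2-one
Product: 25 8-[(E)-2-[(1R,2R)-2-(5,7-dimethoxy-2-oxo-2H-chromen-8-yl)-1,4-dimethylcyclohex-3-en-1-yl]ethenyl]-5,7-dimethoxy-2H-chromen-2-one
Conditions: Pd(OAc)2 (5 mol%), SPhos (10 mol%), K3PO4, THF/H2O, 50 °C; dilute HCl work-up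
Reagents that add atoms: none
Why: Suzuki–Miyaura coupling: oxidative addition of zerovalent palladium into the alkenyl iodide and reductive elimination both proceed with retention, so the E geometry is kept and neither stereocentre is involved. The biaryl phosphine is chosen for di-ortho-substituted boronates, and phosphate is mild towards the lactones.

## Compound list

1 | 2-hydroxy-4,6-dimethoxybenzaldehyde | COc1cc(O)c(C=O)c(OC)c1 | starting material
2 | dimethyl malonate | COC(=O)CC(=O)OC | starting material
3 | dimethyl 2-[(2-hydroxy-4,6-dimethoxyphenyl)methylidene]propanedioate | COC(=O)C(=Cc1c(O)cc(OC)cc1OC)C(=O)OC | intermediate (not isolated)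
4 | methyl 5,7-dimethoxy-2-oxo-2H-chromene-3-carboxylate | COC(=O)c1cc2c(OC)cc(OC)cc2oc1=O | intermediate
5 | 3-(trimethylsilyl)prop-2-yn-1-ol | OCC#C[Si](C)(C)C | starting material
6 | 4-methyl-3-(trimethylsilyl)-2,5-dihydro-1,2-oxamagnesole (cyclic alkenylmagnesium alkoxide, silicon cis to methyl) | CC1=C([Si](C)(C)C)[Mg]OC1 | intermediate (not isolated)
7 | (E)-2-methyl-3-(trimethylsilyl)prop-2-en-1-ol | OC/C(C)=C/[Si](C)(C)C | intermediate
8 | (E)-2-methyl-3-(trimethylsilyl)prop-2-enal | O=C/C(C)=C/[Si](C)(C)C | intermediate
9 | (E)-trimethyl(2-methylbuta-1,3-dien-1-yl)silane | C=C/C(C)=C/[Si](C)(C)C | intermediate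
10 | cis-fused methyl 1,3-dimethoxy-9-methyl-6-oxo-10-(trimethylsilyl)-7,10-dihydro-6H-benzo[c]chromene-6a(10aH)-carboxylate (ring fusion as in 11, C10 epimers) | O=C2[C@@]1(C(=O)OC)CC=C(C)C([Si](C)(C)C)[C@H]1c1c(OC)cc(OC)cc1O2 | intermediate (not isolated)
11 | methyl (6aS,10aS)-1,3-dimethoxy-9-methyl-6-oxo-7,8-dihydro-6H-benzo[c]chromene-6a(10aH)-carboxylate | O=C2[C@@]1(C(=O)OC)CCC(C)=C[C@H]1c1c(OC)cc(OC)cc1O2 | intermediate
12 | methyl (6aR,10aS)-6-hydroxy-1,3-dimethoxy-9-methyl-7,8-dihydro-6H-benzo[c]chromene-6a(10aH)-carboxylate (C6 epimers) | OC2[C@@]1(C(=O)OC)CCC(C)=C[C@H]1c1c(OC)cc(OC)cc1O2 | intermediate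
13 | methyl (6aR,10aS)-1,3,6-trimethoxy-9-methyl-7,8-dihydro-6H-benzo[c]chromene-6a(10aH)-carboxylate (C6 epimers) | COC2[C@@]1(C(=O)OC)CCC(C)=C[C@H]1c1c(OC)cc(OC)cc1O2 | intermediate
14 | [(6aS,10aS)-1,3,6-trimethoxy-9-methyl-7,8-dihydro-6H-benzo[c]chromen-6a(10aH)-yl]methanol (C6 epimers) | COC2[C@@]1(CO)CCC(C)=C[C@H]1c1c(OC)cc(OC)cc1O2 | intermediate
15 | [(6aS,10aS)-1,3,6-trimethoxy-9-methyl-7,8-dihydro-6H-benzo[c]chromen-6a(10aH)-yl]methyl methanesulfonate (C6 epimers) | COC2[C@@]1(COS(C)(=O)=O)CCC(C)=C[C@H]1c1c(OC)cc(OC)cc1O2 | intermediate
16 | (6aS,10aS)-1,3,6-trimethoxy-6a,9-dimethyl-6a,7,8,10a-tetrahydro-6H-benzo[c]chromene (C6 epimers) | COC2[C@@]1(C)CCC(C)=C[C@H]1c1c(OC)cc(OC)cc1O2 | intermediate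
17 | (6aS,10aS)-1,3-dimethoxy-6a,9-dimethyl-6a,7,8,10a-tetrahydro-6H-benzo[c]chromen-6-ol (C6 epimers) | OC2[C@@]1(C)CCC(C)=C[C@H]1c1c(OC)cc(OC)cc1O2 | intermediate
18 | 2-[(1R,6S)-6-[(E)-2-iodoethenyl]-3,6-dimethylcyclohex-2-en-1-yl]-3,5-dimethoxyphenol | I/C=C/[C@@]1(C)CCC(C)=C[C@H]1c1c(OC)cc(OC)cc1O | intermediate
19 | 2-hydroxy-3-[(1R,6S)-6-[(E)-2-iodoethenyl]-3,6-dimethylcyclohex-2-en-1-yl]-4,6-dimethoxybenzaldehyde | I/C=C/[C@@]1(C)CCC(C)=C[C@H]1c1c(OC)cc(OC)c(C=O)c1O | intermediate
20 | 2-formyl-6-[(1R,6S)-6-[(E)-2-iodoethenyl]-3,6-dimethylcyclohex-2-en-1-yl]-3,5-dimethoxyphenyl 2-(triphenyl-λ5-phosphanylidene)acetate | I/C=C/[C@@]1(C)CCC(C)=C[C@H]1c1c(OC)cc(OC)c(C=O)c1OC(=O)C=P(c1ccccc1)(c1ccccc1)c1ccccc1 | intermediate (not isolated)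
21 | 8-[(1R,6S)-6-[(E)-2-iodoethenyl]-3,6-dimethylcyclohex-2-en-1-yl]-5,7-dimethoxy-2H-chromen-2-one | I/C=C/[C@@]1(C)CCC(C)=C[C@H]1c1c(OC)cc(OC)c2ccc(=O)oc12 | intermediate
22 | 5,7-dimethoxy-2H-chromen-2-one (5,7-dimethoxycoumarin) | COc1cc(OC)c2ccc(=O)oc2c1 | starting material
23 | 8-iodo-5,7-dimethoxy-2H-chromen-2-one | COc1cc(OC)c2ccc(=O)oc2c1I | intermediate
24 | 5,7-dimethoxy-8-(4,4,5,5-tetramethyl-1,3,2-dioxaborolan-2-yl)-2H-chromen-2-one | COc1cc(OC)c2ccc(=O)oc2c1B1OC(C)(C)C(C)(C)O1 | intermediate
25 | 8-[(E)-2-[(1R,2R)-2-(5,7-dimethoxy-2-oxo-2H-chromen-8-yl)-1,4-dimethylcyclohex-3-en-1-yl]ethenyl]-5,7-dimethoxy-2H-chromen-2-one | COc1cc(OC)c2ccc(=O)oc2c1/C=C/[C@@]1(C)CCC(C)=C[C@H]1c1c(OC)cc(OC)c2ccc(=O)oc12 | target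

## Step count and least certain steps

Total step count: 17. Longest linear sequence: 14 steps (steps 2–14 and 17, from 5 to 25).

**Step 5 (key step, proposed new method).**
- Most likely failures: no cycloaddition at all, because the two methoxy groups turn the dienophile into a push–pull system and the peri methoxy group shields C4. Loss of silicon from the zwitterionic stage before ring closure, which would give a dienyl conjugate adduct. Reversal of regiochemistry for steric reasons. Poor facial selectivity of the chelate.
- Fallback (known chemistry): setting out from 4 and 9, the cycloaddition would be run without any chiral catalyst under 10–12 kbar in CH2Cl2, the established mode of reaction of 3-alkoxycarbonylcoumarins with alkyl butadienes. This gives racemic silyl adduct F1, which CF3CO2H converts to racemic cis-lactone F2. F2 would be resolved by preparative chromatography on a polysaccharide chiral stationary phase, and the (6aS,10aS) enantiomer is 11.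

**Step 6.**
- Most likely failure: over-reduction of the lactol aluminate, or competing reduction of the methyl ester, since both carbonyls sit on the same hindered carbon.
- Fallback: from 11, NaBH4 in THF/MeOH at 0 °C reduces only the aryl ester and gives methyl (1R,2S)-1-(hydroxymethyl)-2-(2-hydroxy-4,6-dimethoxyphenyl)-4-methylcyclohex-3-ene-1-carboxylate F3. Parikh–Doering oxidation (SO3·pyridine, DMSO, i-Pr2NEt) of its primary alcohol gives the aldehyde, which closes onto the phenol and returns to 12.

**Step 10.**
- Most likely failure: hydride attack at sulfur, which returns alcohol 14, or substitution at the neopentyl carbon so slow that demethylation of aryl ethers sets in on prolonged heating.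
- Fallback: from 14, NaH, CS2 and MeI give O-{[(6aS,10aS)-1,3,6-trimethoxy-9-methyl-7,8-dihydro-6H-benzo[c]chromen-6a(10aH)-yl]methyl} S-methyl carbonodithioate F4. Barton–McCombie deoxygenation (Bu3SnH, AIBN, toluene, reflux) returns to 16. It needs no substitution at carbon, and without a β-hydrogen there is no Chugaev elimination.

**Step 12.**
- Most likely failure: the lactol stays closed so the olefination stalls, or the phenol protonates the organochromium reagent.
- Fallback: from 17, Seyferth–Gilbert homologation with the Ohira–Bestmann reagent (K2CO3, MeOH), which opens lactols under its basic conditions, gives 2-[(1R,6S)-6-ethynyl-3,6-dimethylcyclohex-2-en-1-yl]-3,5-dimethoxyphenol F5. Hydrozirconation with excess Cp2Zr(H)Cl followed by iodine returns to 18 with E geometry.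

**Step 15.**
- Most likely failure: iodination at C6 or C3 instead of C8, or double iodination.
- Fallback: from 1, phenol-directed ortho-iodination with benzyltrimethylammonium dichloroiodate and NaHCO3 in CH2Cl2/MeOH gives 2-hydroxy-3-iodo-4,6-dimethoxybenzaldehyde F6. Annulation with the Bestmann ylide as in step 14 passes through 2-formyl-6-iodo-3,5-dimethoxyphenyl 2-(triphenyl-λ5-phosphanylidene)acetate F7 and returns to 23.

**Step 17.**
- Most likely failure: protodeboronation of the di-ortho-oxygenated aryl boronate outrunning transmetalation, or opening of a lactone by the aqueous base.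
- Fallback: the polarity is reversed. From 21, borylation of the alkenyl iodide (B2pin2, PdCl2(dppf), KOPh, toluene, 50 °C) gives 8-[(1R,6R)-3,6-dimethyl-6-[(E)-2-(4,4,5,5-tetramethyl-1,3,2-dioxaborolan-2-yl)ethenyl]cyclohex-2-en-1-yl]-5,7-dimethoxy-2H-chromen-2-one F8. Coupling of this robust alkenyl boronate with iodide 23 (Pd(OAc)2, SPhos, K3PO4) returns to 25 and bypasses step 16.

## Further compounds

F1 | step 5 | racemic cis-fused methyl 1,3-dimethoxy-9-methyl-6-oxo-10-(trimethylsilyl)-7,10-dihydro-6H-benzo[c]chromene-6a(10aH)-carboxylate (both enantiomers, C10 epimers) | O=C2[C@@]1(C(=O)OC)CC=C(C)C([Si](C)(C)C)[C@H]1c1c(OC)cc(OC)cc1O2.O=C2[C@]1(C(=O)OC)CC=C(C)C([Si](C)(C)C)[C@@H]1c1c(OC)cc(OC)cc1O2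
F2 | step 5 | racemic methyl (6aS*,10aS*)-1,3-dimethoxy-9-methyl-6-oxo-7,8-dihydro-6H-benzo[c]chromene-6a(10aH)-carboxylate (both enantiomers) | O=C2[C@@]1(C(=O)OC)CCC(C)=C[C@H]1c1c(OC)cc(OC)cc1O2.O=C2[C@]1(C(=O)OC)CCC(C)=C[C@@H]1c1c(OC)cc(OC)cc1O2
F3 | step 6 | methyl (1R,2S)-1-(hydroxymethyl)-2-(2-hydroxy-4,6-dimethoxyphenyl)-4-methylcyclohex-3-ene-1-carboxylate | COC(=O)[C@]1(CO)CCC(C)=C[C@H]1c1c(OC)cc(OC)cc1O
F4 | step 10 | O-{[(6aS,10aS)-1,3,6-trimethoxy-9-methyl-7,8-dihydro-6H-benzo[c]chromen-6a(10aH)-yl]methyl} S-methyl carbonodithioate (C6 epimers) | COC2[C@@]1(COC(=S)SC)CCC(C)=C[C@H]1c1c(OC)cc(OC)cc1O2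
F5 | step 12 | 2-[(1R,6S)-6-ethynyl-3,6-dimethylcyclohex-2-en-1-yl]-3,5-dimethoxyphenol | C#C[C@@]1(C)CCC(C)=C[C@H]1c1c(OC)cc(OC)cc1O
F6 | step 15 | 2-hydroxy-3-iodo-4,6-dimethoxybenzaldehyde | O=Cc1c(O)c(I)c(OC)cc1OC
F7 | step 15 | 2-formyl-6-iodo-3,5-dimethoxyphenyl 2-(triphenyl-λ5-phosphanylidene)acetate | O=Cc1c(OC(=O)C=P(c2ccccc2)(c2ccccc2)c2ccccc2)c(I)c(OC)cc1OC
F8 | step 17 | 8-[(1R,6R)-3,6-dimethyl-6-[(E)-2-(4,4,5,5-tetramethyl-1,3,2-dioxaborolan-2-yl)ethenyl]cyclohex-2-en-1-yl]-5,7-dimethoxy-2H-chromen-2-one | CC1(C)OB(/C=C/[C@@]2(C)CCC(C)=C[C@H]2c2c(OC)cc(OC)c3ccc(=O)oc23)OC1(C)C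
A1 | alternative 1 | 2-[(1R,6R)-6-ethenyl-3,6-dimethylcyclohex-2-en-1-yl]-5-methoxy-3-{[tri(propan-2-yl)silyl]oxy}phenol | C=C[C@@]1(C)CCC(C)=C[C@H]1c1c(O)cc(OC)cc1O[Si](C(C)C)(C(C)C)C(C)C
A2 | alternative 1 | ({[(1R,6R)-6-ethenyl-3,6-dimethylcyclohex-2-en-1-yl]ethynyl}oxy)tri(propan-2-yl)silane | C=C[C@@]1(C)CCC(C)=C[C@H]1C#CO[Si](C(C)C)(C(C)C)C(C)C
A3 | alternative 1 | 3-methoxycyclobut-2-en-1-one | COC1=CC(=O)C1
A4 | alternative 2 | 2-[(1R,6R)-6-ethenyl-3,6-dimethylcyclohex-2-en-1-yl]-1,5-dimethoxy-3-(methoxymethoxy)benzene | C=C[C@@]1(C)CCC(C)=C[C@H]1c1c(OCOC)cc(OC)cc1OC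
A5 | alternative 2 | 1,5-dimethoxy-3-(methoxymethoxy)-2-[(1R,4R)-4-methyl-4-(3-methylbut-3-en-1-yl)cyclobut-2-en-1-yl]benzene | C=C(C)CC[C@]1(C)C=C[C@H]1c1c(OCOC)cc(OC)cc1OC
A6 | alternative 3 | (6aS,10aS)-1,3-dimethoxy-6a,9-dimethyl-6a,7,8,10a-tetrahydro-6H-benzo[c]chromen-6-one | O=C2[C@@]1(C)CCC(C)=C[C@H]1c1c(OC)cc(OC)cc1O2
A7 | alternative 3 | 3,5-dimethoxyphenyl (1S)-4-hydroxy-1,4-dimethylcyclohex-2-ene-1-carboxylate (C4 epimers) | O=C(Oc1cc(OC)cc(OC)c1)[C@@]1(C)CCC(C)(O)C=C1
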